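**Retrosynthetic overview**
1. Target ⇒ halimenoic acid + oxetan-3-ol: the ester C–O bond is made last, by an enantioselective ring-opening carboxylysis that also sets the glycerol C-2 centre.
2. Acid ⇒ ring A by Diels–Alder reaction of a ring-B 2-vinylcyclohexene with methacrolein (C-4/C-5 and C-2/C-3 bonds; the alkene lands at C-1/C-10), then CHO → CH3.
3. Diene ⇒ 2,2,3-trisubstituted cyclohexanone (ring B) via enol triflate and vinylation.
4. Ketone ⇒ 2-alkylcyclohex-2-enone by asymmetric methyl conjugate addition and enolate methylation (C-8, C-9).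
5. Enone ⇒ 2-iodocyclohexenone + C6 iodo ester from desymmetrised dimethyl 3-methylglutarate (C-13). Ring order: ring B (from cyclohexenone) first, ring A second.

Assumption: positions are cited in halimane numbering, and for the catalyst-controlled steps 6 and 9 the catalyst antipode chosen is the one expected to give the drawn configuration; if a pilot run shows the opposite sense, its mirror image is used with no other change. The sense of induction in step 11 is assigned from a pilot run.

**Route**

Step 1
Reactants: 1 dimethyl 3-methylpentanedioate (dimethyl 3-methylglutarate)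
Product: 2 (3R)-5-methoxy-3-methyl-5-oxopentanoic acid
Conditions: pig liver esterase, phosphate buffer pH 7/MeOH 4:1, −10 °C, pH held with 1 M NaOH; HCl to pH 2
Reagents that add atoms: water (O)
Why: Enzymatic desymmetrisation; the esterase hydrolyses the pro-S ester group of the prochiral diester, which fixes the future C-13 centre as R.

Step 2
Reactants: 2 (3R)-5-methoxy-3-methyl-5-oxopentanoic acid
Product: 3 methyl (3R)-5-hydroxy-3-methylpentanoate
Conditions: BH3·SMe2 (1.1 equiv), THF, 0 → 20 °C; cold neutral aqueous work-up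
Reagents that add atoms: none
Why: Chemoselective borane reduction of the free carboxylic acid in the presence of the methyl ester; the stereocentre is not touched.

Step 3
Reactants: 3 methyl (3R)-5-hydroxy-3-methylpentanoate
Product: 4 methyl (3S)-5-iodo-3-methylpentanoate
Conditions: I2, PPh3, imidazole, CH2Cl2, 0 °C (crude 3 used at once)
Reagents that add atoms: iodine (II)
Why: Appel-type iodination of the primary alcohol under neutral conditions outruns lactonisation; the descriptor becomes S only through the CIP priorities.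

Step 4
Reactants: 5 cyclohex-2-en-1-one
Product: 6 2-iodocyclohex-2-en-1-one
Conditions: I2 (1.5 equiv), pyridine/CH2Cl2 1:1, 0 → 20 °C
Reagents that add atoms: iodine (II)
Why: Pyridine-mediated α-iodination of an enone (conjugate addition, iodination, elimination) gives the 2-iodoenone regiospecifically.

Step 5
Reactants: 4 methyl (3S)-5-iodo-3-methylpentanoate; 6 2-iodocyclohex-2-en-1-one
Product: 8 methyl (3R)-3-methyl-5-(6-oxocyclohex-1-en-1-yl)pentanoate, via organozinc iodide 7 (not isolated)
Conditions: Zn dust, LiCl, THF, 40 °C; then 6, Pd2(dba)3 (2 mol %), SPhos (8 mol %), THF, 25 °C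
Reagents that add atoms: none
Why: Zinc insertion into the primary iodide and Negishi coupling with the α-iodoenone under zerovalent palladium tolerate ester and enone and join C-11 to C-9.

Step 6
Reactants: 8 methyl (3R)-3-methyl-5-(6-oxocyclohex-1-en-1-yl)pentanoate
Product: 10 methyl (3R)-5-[(1R,2R)-1,2-dimethyl-6-oxocyclohexyl]-3-methylpentanoate, via magnesium enolate 9 (not isolated)
Conditions: MeMgBr (1.2 equiv, added over 2 h), Cu(OTf)2 (3 mol %), chiral imidazolinium chloride (N-heterocyclic carbene precursor, 4 mol %), Et2O, −30 °C; then MeI (5 equiv), DMPU, −30 → 20 °C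
Reagents that add atoms: methylmagnesium bromide (C[Mg]Br); iodomethane (CI)
Why: Copper-catalysed asymmetric conjugate addition places the C-8 methyl on the ligand-selected enone face (catalyst control, the remote C-13 centre has no influence), and the regiodefined magnesium enolate is then methylated anti to that pseudo-axial methyl, giving the trans-dimethyl (8R,9R) array with the side chain cis to the C-8 methyl; the ester survives because MeMgBr is kept dilute at −30 °C and acylation of the enolate by the ester would give a non-enolisable β-diketone and is reversible.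

Step 7
Reactants: 10 methyl (3R)-5-[(1R,2R)-1,2-dimethyl-6-oxocyclohexyl]-3-methylpentanoate
Product: 12 methyl (3R)-5-[(1R,6R)-1,6-dimethyl-2-(trifluoromethanesulfonyloxy)cyclohex-2-en-1-yl]-3-methylpentanoate, via potassium enolate 11 (not isolated)
Conditions: KN(SiMe3)2 (1.05 equiv), THF, −78 °C; PhNTf2 (1.2 equiv), −78 → 0 °C
Reagents that add atoms: N-phenylbis(trifluoromethanesulfonimide) (O=S(=O)(N(c1ccccc1)S(=O)(=O)C(F)(F)F)C(F)(F)F)
Why: C-9 is quaternary, so the ketone can only enolise toward C-5, and O-triflation of that enolate gives a single enol triflate (regiospecific enol triflate formation).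

Step 8
Reactants: 12 methyl (3R)-5-[(1R,6R)-1,6-dimethyl-2-(trifluoromethanesulfonyloxy)cyclohex-2-en-1-yl]-3-methylpentanoate
Product: 13 methyl (3R)-5-[(1R,6R)-2-ethenyl-1,6-dimethylcyclohex-2-en-1-yl]-3-methylpentanoate
Conditions: tributyl(vinyl)stannane (1.3 equiv), Pd(PPh3)4 (5 mol %), LiCl (3 equiv), THF, 65 °C
Reagents that add atoms: tributyl(vinyl)stannane (C=C[Sn](CCCC)(CCCC)CCCC)
Why: LiCl-assisted Stille coupling of the enol triflate installs C-1/C-2 and gives a 2-vinylcyclohexene diene that the adjacent quaternary carbon holds s-cis.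

Step 9
Reactants: 13 methyl (3R)-5-[(1R,6R)-2-ethenyl-1,6-dimethylcyclohex-2-en-1-yl]-3-methylpentanoate; 14 2-methylprop-2-enal (methacrolein)
Product: 15 methyl (3R)-5-[(1R,2R,4aR,5S)-5-formyl-1,2,5-trimethyl-1,2,3,4,4a,5,6,7-octahydronaphthalen-1-yl]-3-methylpentanoate
Conditions: 14 (4 equiv), (S)-B-(o-tolyl) diphenylprolinol oxazaborolidine·HNTf2 (15 mol %), CH2Cl2, −78 → −40 °C
Reagents that add atoms: none
Why: Lewis-acid-catalysed Diels–Alder reaction with the "ortho" regiochemistry of 1-vinylcyclohexenes (ring terminus C-5 bonds to the methyl-bearing α-carbon of methacrolein) closes ring A with the alkene necessarily at C-1/C-10; the chiral oxazaborolidinium ion shields one face of the bound enal and the endo-formyl transition state then decides which diene face reacts, so C-5 (H α) is set under catalyst control on a diene with negligible facial bias of its own, while the C-4 centre is erased in step 10.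

Step 10
Reactants: 15 methyl (3R)-5-[(1R,2R,4aR,5S)-5-formyl-1,2,5-trimethyl-1,2,3,4,4a,5,6,7-octahydronaphthalen-1-yl]-3-methylpentanoate
Product: 18 (3R)-3-methyl-5-[(1R,2R,4aS)-1,2,5,5-tetramethyl-1,2,3,4,4a,5,6,7-octahydronaphthalen-1-yl]pentanoic acid, via aldehyde carboxylate salt 16 (not isolated), via hydrazone carboxylate salt 17 (not isolated)
Conditions: KOH (6 equiv), diethylene glycol/H2O, 100 °C, 1 h; N2H4·H2O (5 equiv), 130 °C, 2 h, then distil to 195 °C, 4 h; HCl work-up
Reagents that add atoms: potassium hydroxide ([K+].[OH-])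
Why: Saponification followed by Wolff–Kishner (Huang–Minlon) reduction turns the neopentyl aldehyde into the second C-4 methyl and frees the acid in one pot; no stereocentre is touched and the isolated trisubstituted alkene is inert to base.

Step 11
Reactants: 18 (3R)-3-methyl-5-[(1R,2R,4aS)-1,2,5,5-tetramethyl-1,2,3,4,4a,5,6,7-octahydronaphthalen-1-yl]pentanoic acid; 19 oxetan-3-ol
Product: 20 (2R)-2,3-dihydroxypropyl (3R)-3-methyl-5-[(1R,2R,4aS)-1,2,5,5-tetramethyl-1,2,3,4,4a,5,6,7-octahydronaphthalen-1-yl]pentanoate (CNP0244134.2)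
Conditions: 19 (3 equiv), TRIP [3,3′-bis(2,4,6-triisopropylphenyl)-1,1′-binaphthyl-2,2′-diyl hydrogen phosphate] (10 mol %, enantiomer giving the R centre at glycerol C-2), toluene, 30 °C, 48 h; chromatography on boric-acid-treated silica
Reagents that add atoms: none
Why: Proposed new method: a confined chiral phosphoric acid acts bifunctionally, its P–OH hydrogen-bonding to and activating the oxetane oxygen while its P=O accepts the carboxylic acid proton, so that the carboxyl oxygen of 18 attacks one of the two enantiotopic CH2 groups of oxetan-3-ol in an SN2 ring opening driven by about 25 kcal/mol of strain release, with the free 3-OH as a third hydrogen-bond anchor in the chiral pocket; this forms the ester C–O bond and sets the glycerol C-2 centre (R) with no protecting group and no by-product, and the closest known reactions are chiral-phosphoric-acid-catalysed carboxylysis of meso-epoxides and chiral-phosphoric-acid-catalysed desymmetrisation of 3-substituted oxetanes by thiol or halide nucleophiles.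

**Compound list**
1 | dimethyl 3-methylpentanedioate | COC(=O)CC(C)CC(=O)OC | starting material
2 | (3R)-5-methoxy-3-methyl-5-oxopentanoic acid | C[C@H](CC(=O)O)CC(=O)OC | intermediate
3 | methyl (3R)-5-hydroxy-3-methylpentanoate | C[C@H](CCO)CC(=O)OC | intermediate
4 | methyl (3S)-5-iodo-3-methylpentanoate | C[C@H](CCI)CC(=O)OC | intermediate
5 | cyclohex-2-en-1-one | O=C1C=CCCC1 | starting material
6 | 2-iodocyclohex-2-en-1-one | O=C1C(I)=CCCC1 | intermediate
7 | [(3S)-5-methoxy-3-methyl-5-oxopentyl]zinc iodide | C[C@H](CC[Zn]I)CC(=O)OC | intermediate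
8 | methyl (3R)-3-methyl-5-(6-oxocyclohex-1-en-1-yl)pentanoate | C[C@H](CCC1=CCCCC1=O)CC(=O)OC | intermediate
9 | methyl (3R)-5-[(6R)-2-(bromomagnesiooxy)-6-methylcyclohex-1-en-1-yl]-3-methylpentanoate | C[C@H](CCC1=C(O[Mg]Br)CCC[C@H]1C)CC(=O)OC | intermediate
10 | methyl (3R)-5-[(1R,2R)-1,2-dimethyl-6-oxocyclohexyl]-3-methylpentanoate | C[C@H](CC[C@@]1(C)C(=O)CCC[C@H]1C)CC(=O)OC | intermediate
11 | potassium (5R,6R)-6-[(3R)-5-methoxy-3-methyl-5-oxopentyl]-5,6-dimethylcyclohex-1-en-1-olate | C[C@H](CC[C@@]1(C)C([O-])=CCC[C@H]1C)CC(=O)OC.[K+] | intermediate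
12 | methyl (3R)-5-[(1R,6R)-1,6-dimethyl-2-(trifluoromethanesulfonyloxy)cyclohex-2-en-1-yl]-3-methylpentanoate | C[C@H](CC[C@@]1(C)C(OS(=O)(=O)C(F)(F)F)=CCC[C@H]1C)CC(=O)OC | intermediate
13 | methyl (3R)-5-[(1R,6R)-2-ethenyl-1,6-dimethylcyclohex-2-en-1-yl]-3-methylpentanoate | C[C@H](CC[C@@]1(C)C(C=C)=CCC[C@H]1C)CC(=O)OC | intermediate
14 | 2-methylprop-2-enal | CC(=C)C=O | starting material
15 | methyl (3R)-5-[(1R,2R,4aR,5S)-5-formyl-1,2,5-trimethyl-1,2,3,4,4a,5,6,7-octahydronaphthalen-1-yl]-3-methylpentanoate (endo adduct, formyl β at C-4) | C[C@H](CC[C@@]1(C)C2=CCC[C@](C)(C=O)[C@@H]2CC[C@H]1C)CC(=O)OC | intermediate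
16 | potassium (3R)-5-[(1R,2R,4aR,5S)-5-formyl-1,2,5-trimethyl-1,2,3,4,4a,5,6,7-octahydronaphthalen-1-yl]-3-methylpentanoate | C[C@H](CC[C@@]1(C)C2=CCC[C@](C)(C=O)[C@@H]2CC[C@H]1C)CC(=O)[O-].[K+] | intermediate
17 | potassium (3R)-5-[(1R,2R,4aR,5S)-5-(hydrazinylidenemethyl)-1,2,5-trimethyl-1,2,3,4,4a,5,6,7-octahydronaphthalen-1-yl]-3-methylpentanoate | C[C@H](CC[C@@]1(C)C2=CCC[C@](C)(C=NN)[C@@H]2CC[C@H]1C)CC(=O)[O-].[K+] | intermediate
18 | (3R)-3-methyl-5-[(1R,2R,4aS)-1,2,5,5-tetramethyl-1,2,3,4,4a,5,6,7-octahydronaphthalen-1-yl]pentanoic acid | C[C@H](CC[C@@]1(C)C2=CCCC(C)(C)[C@@H]2CC[C@H]1C)CC(=O)O | intermediate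
19 | oxetan-3-ol | OC1COC1 | starting material
20 | (2R)-2,3-dihydroxypropyl (3R)-3-methyl-5-[(1R,2R,4aS)-1,2,5,5-tetramethyl-1,2,3,4,4a,5,6,7-octahydronaphthalen-1-yl]pentanoate | C[C@H](CC[C@@]1(C)C2=CCCC(C)(C)[C@@H]2CC[C@H]1C)CC(=O)OC[C@H](O)CO | target

**Step count**
Total steps: 11. Longest linear sequence: 10 (steps 1, 2, 3, 5, 6, 7, 8, 9, 10, 11); step 4 is a one-step side branch.

**Three steps most likely to fail**

Step 11 (the new carboxylysis). The oxetane may be too poor an electrophile for a carboxylic acid under phosphoric acid catalysis, and acid-catalysed 1,2-acyl migration in the product would erode the ee. The fallback is the known chiral-pool esterification. It sets out from acid 18: DCC/DMAP coupling with commercial (S)-solketal gives the solketal ester F1, and mild acetonide cleavage (Dowex 50W, H+ form, MeOH, 20 °C, or Me2BBr at −50 °C) comes back to the route at target 20.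

Step 9 (Diels–Alder). The hindered diene may react slowly, and C-5 depends on both the facial shielding by the catalyst and a high endo/exo ratio. The fallback closes ring A by cation–olefin cyclisation. It sets out from triflate 12: B-alkyl Suzuki coupling with the 9-BBN adduct of 4-methylpenta-1,3-diene (PdCl2(dppf), K3PO4, DMF/THF) gives the homoprenyl cyclohexene F2. ClSO3H in 2-nitropropane at −78 °C then cyclises it to the halimenoate methyl ester F3. In this fallback C-5 is under substrate control only, so the C-5 epimer and the 5(10)-ene isomer must be removed on AgNO3-impregnated silica. LiOH hydrolysis comes back to the route at acid 18.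

Step 6 (conjugate addition and methylation). Enantioselectivity for methyl transfer to a 2-alkyl enone may be modest, and the Grignard reagent may touch the ester. The fallback takes C-8 from the chiral pool. It sets out from iodide 4: the kinetic α′-enolate of commercial (R)-pulegone (LiN(iPr)2, THF/DMPU, −78 → −20 °C) is alkylated with 4 to give the 6-alkylpulegone F4. A second LiN(iPr)2/MeI alkylation, anti to the ring methyl, gives the 6-alkyl-6-methylpulegone F5. Retro-aldol loss of the isopropylidene group (aqueous HCl, reflux, which also hydrolyses the ester) gives the keto acid F6, and Fischer esterification (MeOH, H2SO4) comes back to the route at ketone 10.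

Further compounds
F1 | step 11 | [(4R)-2,2-dimethyl-1,3-dioxolan-4-yl]methyl (3R)-3-methyl-5-[(1R,2R,4aS)-1,2,5,5-tetramethyl-1,2,3,4,4a,5,6,7-octahydronaphthalen-1-yl]pentanoate | C[C@H](CC[C@@]1(C)C2=CCCC(C)(C)[C@@H]2CC[C@H]1C)CC(=O)OC[C@H]3COC(C)(C)O3
F2 | step 9 | methyl (3R)-5-[(1R,6R)-1,6-dimethyl-2-(4-methylpent-3-en-1-yl)cyclohex-2-en-1-yl]-3-methylpentanoate | C[C@H](CC[C@@]1(C)C(CCC=C(C)C)=CCC[C@H]1C)CC(=O)OC
F3 | step 9 | methyl (3R)-3-methyl-5-[(1R,2R,4aS)-1,2,5,5-tetramethyl-1,2,3,4,4a,5,6,7-octahydronaphthalen-1-yl]pentanoate | C[C@H](CC[C@@]1(C)C2=CCCC(C)(C)[C@@H]2CC[C@H]1C)CC(=O)OC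
F4 | step 6 | methyl (3R)-3-methyl-5-[(2R)-2-methyl-6-oxo-5-(propan-2-ylidene)cyclohexyl]pentanoate (both epimers at ring C-1) | C[C@H](CCC1C(=O)C(=C(C)C)CC[C@H]1C)CC(=O)OC
F5 | step 6 | methyl (3R)-5-[(1R,2R)-1,2-dimethyl-6-oxo-5-(propan-2-ylidene)cyclohexyl]-3-methylpentanoate | C[C@H](CC[C@@]1(C)C(=O)C(=C(C)C)CC[C@H]1C)CC(=O)OC
F6 | step 6 | (3R)-5-[(1R,2R)-1,2-dimethyl-6-oxocyclohexyl]-3-methylpentanoic acid | C[C@H](CC[C@@]1(C)C(=O)CCC[C@H]1C)CC(=O)O
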